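**Retrosynthetic overview**
1. Target 13 ⇒ protected diester 11 by two mild deprotections: allyl ester (Pd(PPh3)4), then 3-O-silyl ether (HF·pyridine, acidic, so no acyl migration).
2. Key disconnection: both cinnamoyl Cα=Cβ bonds of 11 ⇒ bis(hydrogen malonate) 8 + two 4-hydroxybenzaldehyde 9, by an intermolecular aldol-type (Knoevenagel–Doebner) condensation.
3. 8 ⇒ 4,5-diol 6 + Meldrum's acid 7 (base-free malonylation).
4. 6 ⇒ (−)-quinic acid 1: butane-2,3-diacetal (BDA) on the trans-4,5-diol, methyl → allyl ester, 3-O-TBDPS, BDA removal.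
5. Rings: no carbocycle is built. The cyclohexane ring and its four stereocentres come from 1; a temporary dioxane ring is closed in step 1 and opened in step 5.

Assumption: positions follow the IUPAC quinic acid numbering shown by the SMILES (C3-OH cis to C4-O; C5-O trans to C4-O and cis to CO2H), and "quinate" below always means the ring of 1 with its configuration unchanged.

**Step 1**
Reactants: 1 (−)-quinic acid
Product: 2 methyl 4,5-O-[(2S,3S)-2,3-dimethoxybutane-2,3-diyl]quinate
Conditions: butane-2,3-dione (1.3 equiv), HC(OMe)3 (5 equiv), CSA (5 mol%), MeOH, reflux, 16 h; Et3N quench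
Reagents that add atoms: butane-2,3-dione CC(=O)C(C)=O; methanol CO (ester OMe and both acetal OMe, exchangeable with those of trimethyl orthoformate COC(OC)OC)
Why: Thermodynamically controlled Ley bis-acetalisation picks the only trans-diequatorial diol (O4/O5), the anomeric effect places both new acetal OMe groups axial on a trans-fused chair dioxane (S,S), and Fischer esterification forms the methyl ester in the same pot.

**Step 2**
Reactants: 2 methyl 4,5-O-[(2S,3S)-2,3-dimethoxybutane-2,3-diyl]quinate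
Product: 3 4,5-O-[(2S,3S)-2,3-dimethoxybutane-2,3-diyl]quinic acid
Conditions: LiOH·H2O (2 equiv), THF/H2O 3:1, 0 °C → rt; 1 M HCl to pH 3 at 0 °C, EtOAc extraction
Reagents that add atoms: lithium hydroxide [Li+].[OH-] (its oxygen becomes the carboxyl OH)
Why: Saponification (BAc2 ester hydrolysis) leaves the base-stable BDA acetal untouched, and C1 has no α-hydrogen, so nothing can epimerise.

**Step 3**
Reactants: 3 4,5-O-[(2S,3S)-2,3-dimethoxybutane-2,3-diyl]quinic acid
Product: 4 allyl 4,5-O-[(2S,3S)-2,3-dimethoxybutane-2,3-diyl]quinate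
Conditions: allyl bromide (1.5 equiv), KHCO3 (2 equiv), DMF, rt, 12 h
Reagents that add atoms: allyl bromide C=CCBr
Why: SN2 O-alkylation of the carboxylate; hydrogen carbonate is too weak a base to alkylate the secondary or tertiary hydroxyls.

**Step 4**
Reactants: 4 allyl 4,5-O-[(2S,3S)-2,3-dimethoxybutane-2,3-diyl]quinate
Product: 5 allyl 3-O-(tert-butyldiphenylsilyl)-4,5-O-[(2S,3S)-2,3-dimethoxybutane-2,3-diyl]quinate
Conditions: TBDPSCl (1.5 equiv), imidazole (3 equiv), DMAP (0.2 equiv), DMF, 50 °C, 24 h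
Reagents that add atoms: tert-butyl(chloro)diphenylsilane CC(C)(C)[Si](Cl)(c1ccccc1)c1ccccc1
Why: Imidazole/DMAP-catalysed silylation takes the only secondary hydroxyl (C3-OH), because the tertiary C1-OH is too hindered for this bulky chloride.

**Step 5**
Reactants: 5 allyl 3-O-(tert-butyldiphenylsilyl)-4,5-O-[(2S,3S)-2,3-dimethoxybutane-2,3-diyl]quinate
Product: 6 allyl 3-O-(tert-butyldiphenylsilyl)quinate (1-OH, 4-OH and 5-OH free)
Conditions: TFA/H2O 9:1, 0 °C → rt, 20–30 min; evaporate with toluene below 30 °C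
Reagents that add atoms: none
Why: Acid-catalysed acetal hydrolysis removes the BDA group, while the acid-robust TBDPS ether and the allyl ester survive the short exposure and no C–O bond at a stereocentre is broken.

**Step 6**
Reactants: 6 allyl 3-O-(tert-butyldiphenylsilyl)quinate; 7 Meldrum's acid
Product: 8 allyl 3-O-(tert-butyldiphenylsilyl)-4,5-bis-O-(carboxyacetyl)quinate
Conditions: 7 (2.4 equiv), toluene, 90 °C, 4 h; concentrate, short silica plug
Reagents that add atoms: none
Why: Thermal ring-opening acylation of the two secondary alcohols by Meldrum's acid (loss of acetone) gives the malonic half-esters without base, so no silyl or acyl migration occurs and the deactivated tertiary C1-OH stays free.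

**Step 7**
Reactants: 8 allyl 3-O-(tert-butyldiphenylsilyl)-4,5-bis-O-(carboxyacetyl)quinate; 9 4-hydroxybenzaldehyde
Product: 11 3-O-(tert-butyldiphenylsilyl) derivative of the target's allyl ester, via bis-aldol adduct 10 (not isolated)
Conditions: 9 (3 equiv), piperidine (0.3 equiv), DMAP (0.3 equiv), DMF, rt → 40 °C, 4–5 d
Reagents that add atoms: none
Why: Knoevenagel–Doebner condensation: each malonate half-ester adds as its enol(ate) to the amine-activated aldehyde in an intermolecular aldol-type step (adduct 10), and decarboxylative anti-elimination then gives the conjugated, thermodynamically preferred E-alkenes.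

**Step 8**
Reactants: 11 3-O-(tert-butyldiphenylsilyl) derivative of the target's allyl ester
Product: 12 3-O-(tert-butyldiphenylsilyl) derivative of the target
Conditions: Pd(PPh3)4 (5 mol%), morpholine (5 equiv), THF, rt, 1–2 h; cold 0.5 M HCl wash
Reagents that add atoms: none
Why: Tsuji–Trost deallylation: zerovalent palladium ionises the allyl ester to a π-allyl complex that morpholine traps, and with O3 still silylated the amine cannot trigger 4→3 acyl migration.

**Step 9**
Reactants: 12 3-O-(tert-butyldiphenylsilyl) derivative of the target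
Product: 13 target
Conditions: HF·pyridine (excess), pyridine/THF, 0 °C → rt, 24–48 h; evaporate; C18 chromatography (H2O/MeCN, 0.1% HCO2H)
Reagents that add atoms: none
Why: Fluoride-mediated desilylation in an acidic, non-nucleophilic medium frees the C3-OH last, under conditions where cinnamate esters neither migrate nor hydrolyse.

**Compound list**
1 | (−)-quinic acid, (1S,3R,4S,5R)-1,3,4,5-tetrahydroxycyclohexane-1-carboxylic acid | O[C@@H]1[C@H](O)C[C@@](O)(C(=O)O)C[C@H]1O | starting material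
2 | methyl 4,5-O-[(2S,3S)-2,3-dimethoxybutane-2,3-diyl]quinate (trans-fused dioxane, both OMe axial, 1-OH and 3-OH free) | CO[C@@]1(C)O[C@@H]2[C@H](O)C[C@@](O)(C(=O)OC)C[C@H]2O[C@]1(C)OC | intermediate
3 | 4,5-O-[(2S,3S)-2,3-dimethoxybutane-2,3-diyl]quinic acid | CO[C@@]1(C)O[C@@H]2[C@H](O)C[C@@](O)(C(=O)O)C[C@H]2O[C@]1(C)OC | intermediate
4 | allyl 4,5-O-[(2S,3S)-2,3-dimethoxybutane-2,3-diyl]quinate | CO[C@@]1(C)O[C@@H]2[C@H](O)C[C@@](O)(C(=O)OCC=C)C[C@H]2O[C@]1(C)OC | intermediate
5 | allyl 3-O-(tert-butyldiphenylsilyl)-4,5-O-[(2S,3S)-2,3-dimethoxybutane-2,3-diyl]quinate | CO[C@@]1(C)O[C@@H]2[C@H](O[Si](c3ccccc3)(c3ccccc3)C(C)(C)C)C[C@@](O)(C(=O)OCC=C)C[C@H]2O[C@]1(C)OC | intermediate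
6 | allyl 3-O-(tert-butyldiphenylsilyl)quinate (1,4,5-triol) | O[C@@H]1[C@H](O[Si](c2ccccc2)(c2ccccc2)C(C)(C)C)C[C@@](O)(C(=O)OCC=C)C[C@H]1O | intermediate
7 | Meldrum's acid, 2,2-dimethyl-1,3-dioxane-4,6-dione | CC1(C)OC(=O)CC(=O)O1 | starting material
8 | allyl 3-O-(tert-butyldiphenylsilyl)-4,5-bis-O-(carboxyacetyl)quinate, the bis(hydrogen malonate) | OC(=O)CC(=O)O[C@@H]1[C@H](O[Si](c2ccccc2)(c2ccccc2)C(C)(C)C)C[C@@](O)(C(=O)OCC=C)C[C@H]1OC(=O)CC(=O)O | intermediate
9 | 4-hydroxybenzaldehyde | O=Cc1ccc(O)cc1 | starting material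
10 | allyl 3-O-(tert-butyldiphenylsilyl)-4,5-bis-O-[2-carboxy-3-hydroxy-3-(4-hydroxyphenyl)propanoyl]quinate, bis-aldol adduct (mixture of diastereomers at the four new side-chain carbons, ring configuration unchanged) | OC(=O)C(C(O)c3ccc(O)cc3)C(=O)O[C@@H]1[C@H](O[Si](c2ccccc2)(c2ccccc2)C(C)(C)C)C[C@@](O)(C(=O)OCC=C)C[C@H]1OC(=O)C(C(=O)O)C(O)c4ccc(O)cc4 | intermediate
11 | 3-O-(tert-butyldiphenylsilyl) derivative of the target's allyl ester | O=C(/C=C/c1ccc(O)cc1)O[C@@H]1[C@H](O[Si](c2ccccc2)(c2ccccc2)C(C)(C)C)C[C@@](O)(C(=O)OCC=C)C[C@H]1OC(=O)/C=C/c1ccc(O)cc1 | intermediate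
12 | 3-O-(tert-butyldiphenylsilyl) derivative of the target | O=C(/C=C/c1ccc(O)cc1)O[C@@H]1[C@H](O[Si](c2ccccc2)(c2ccccc2)C(C)(C)C)C[C@@](O)(C(=O)O)C[C@H]1OC(=O)/C=C/c1ccc(O)cc1 | intermediate
13 | target | O=C(/C=C/c1ccc(O)cc1)O[C@@H]1[C@H](O)C[C@@](O)(C(=O)O)C[C@H]1OC(=O)/C=C/c1ccc(O)cc1 | target

**Totals**
Total step count: 9. Longest linear sequence: 9 steps (1 → 13); compounds 7 and 9 are bought.

**Three steps most likely to fail**

Step 7 (double Knoevenagel–Doebner on the vicinal bis-malonate; it may stop at the mono-cinnamate or decarboxylate to acetates). The fallback sets out from 6 and comes back at 12, bypassing steps 6–8. The same aldol-type C–C bond formation is done on the small fragment first, and the ester bonds are made afterwards. Commercial 4-(allyloxy)benzaldehyde and malonic acid are condensed (pyridine, cat. piperidine, 90 °C) to (E)-4-(allyloxy)cinnamic acid F1. Oxalyl chloride with cat. DMF in CH2Cl2 converts it into (E)-4-(allyloxy)cinnamoyl chloride F2. Diol 6 is acylated with F2 (2.6 equiv, pyridine, DMAP, CH2Cl2, 0 → 40 °C) to allyl 3-O-(tert-butyldiphenylsilyl)-4,5-bis-O-[(E)-4-(allyloxy)cinnamoyl]quinate F3. Pd(PPh3)4 with morpholine in THF then removes the allyl ester and both aryl allyl ethers in one operation and gives 12.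

Step 6 (bis-malonylation; the 4-OH next to the bulky silyl ether may react slowly, and prolonged heating risks decarboxylation or lactonisation). The fallback sets out from 6 and comes back at 8. Diol 6 is esterified at 0 °C → rt with commercial mono-tert-butyl malonate (N,N'-diisopropylcarbodiimide, cat. DMAP, CH2Cl2) to allyl 3-O-(tert-butyldiphenylsilyl)-4,5-bis-O-(3-tert-butoxy-3-oxopropanoyl)quinate F4. TFA/CH2Cl2 1:4 (0 °C → rt) cleaves only the two tert-butyl esters and delivers 8.

Step 4 (silylation of the hindered axial C3-OH with a bulky chloride). The fallback sets out from 1 and comes back at 6, so the BDA sequence (steps 1–5) is not needed; regiocontrol comes from the lactone instead of the diacetal. Quinic acid 1 is lactonised (cat. TsOH, toluene/DMF, reflux, Dean–Stark) to 1,5-quinide F5. In F5 the C3-OH is equatorial and the most accessible, and it is silylated selectively (TBDPSCl, imidazole, DMF, 0 °C → rt) to 3-O-(tert-butyldiphenylsilyl)-1,5-quinide F6. LiOH in THF/H2O at 0 °C opens the lactone to 3-O-(tert-butyldiphenylsilyl)quinic acid F7. Its carboxylate is alkylated with allyl bromide and KHCO3 in DMF to give 6.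

**Further compounds**
F1 | step 7 | (E)-4-(allyloxy)cinnamic acid | OC(=O)/C=C/c1ccc(OCC=C)cc1
F2 | step 7 | (E)-4-(allyloxy)cinnamoyl chloride | ClC(=O)/C=C/c1ccc(OCC=C)cc1
F3 | step 7 | allyl 3-O-(tert-butyldiphenylsilyl)-4,5-bis-O-[(E)-4-(allyloxy)cinnamoyl]quinate | O=C(/C=C/c1ccc(OCC=C)cc1)O[C@@H]1[C@H](O[Si](c2ccccc2)(c2ccccc2)C(C)(C)C)C[C@@](O)(C(=O)OCC=C)C[C@H]1OC(=O)/C=C/c1ccc(OCC=C)cc1
F4 | step 6 | allyl 3-O-(tert-butyldiphenylsilyl)-4,5-bis-O-(3-tert-butoxy-3-oxopropanoyl)quinate | CC(C)(C)OC(=O)CC(=O)O[C@@H]1[C@H](O[Si](c2ccccc2)(c2ccccc2)C(C)(C)C)C[C@@](O)(C(=O)OCC=C)C[C@H]1OC(=O)CC(=O)OC(C)(C)C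
F5 | step 4 | 1,5-quinide (quinic acid 1,5-lactone; 1-OH, 3-OH and 4-OH free) | O[C@@H]1[C@H](O)C[C@]2(O)C[C@H]1OC2=O
F6 | step 4 | 3-O-(tert-butyldiphenylsilyl)-1,5-quinide | O[C@@H]1[C@H](O[Si](c3ccccc3)(c3ccccc3)C(C)(C)C)C[C@]2(O)C[C@H]1OC2=O
F7 | step 4 | 3-O-(tert-butyldiphenylsilyl)quinic acid | O[C@@H]1[C@H](O[Si](c2ccccc2)(c2ccccc2)C(C)(C)C)C[C@@](O)(C(=O)O)C[C@H]1O
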